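**Retrosynthetic overview**
1. Feature: the (2R,3R)-erythro unit 3,4-dihydroxyphenyl–Cβ(OH)–Cα(OAr)–CO2H is, atom for atom, ring B, C2, C3 and C4 of the pyranone ring of (2R,3R)-taxifolin. Only the C4–C4a bond to ring A is surplus.
2. Carboxyl C–O ⇒ C4–C4a. A Baeyer–Villiger oxygen insertion expands the six-membered pyranone to a seven-membered 1,5-benzodioxepin-2-one. This is the only ring made (step 3) and it is opened again in step 5. The three arenes of the target are bought.
3. Aryl–O–Cα ⇒ SNAr of Cα–OH on 3-allyloxy-4-fluorobenzaldehyde (Cα–O retained) while ring A still masks Cβ–O. Ring A then leaves as a p-quinone (Ce(IV), then alkoxy exchange) by cleavage of its own C8a–O bond.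
4. Cinnamate C=C ⇒ Wittig reaction with the phosphorane of (R)-danshensu. Seven allyl groups are removed in one Pd(0) step.

Key step: step 3

Remark: commercial (+)-taxifolin is taken as the (2R,3R) enantiomer and danshensu as the free (R)-acid. Ring A atoms keep their taxifolin numbers (C4a, C5, C7, C8a) in all comments.

**Step 1**
Reactants: 1 (2R,3R)-taxifolin
Product: 2 (2R,3R)-5,7,3',4'-tetra-O-benzyltaxifolin (3-OH free)
Conditions: BnBr (5 equiv), K2CO3, cat. TBAI, DMF, 0 °C → rt, Ar
Reagents that add atoms: benzyl bromide, BrCc1ccccc1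
Why: Williamson O-alkylation in which carbonate deprotonates only the four phenols (the chelated 5-OH last), the aliphatic 3-OH stays free, and early capping of the acidic 7- and 4'-OH shuts off the phenoxide-driven opening of the C2–O1 bond that would epimerise C2.

**Step 2**
Reactants: 2 tetra-O-benzyltaxifolin
Product: 3 (2R,3R)-3-O-acetyl-5,7,3',4'-tetra-O-benzyltaxifolin
Conditions: Ac2O, pyridine, cat. DMAP, CH2Cl2, 0 °C → rt
Reagents that add atoms: acetic anhydride, CC(=O)OC(C)=O
Why: DMAP-catalysed acylation of the only free hydroxyl under weakly basic conditions that do not enolise C3, which installs the group that blocks α-ketol cleavage and lowers the migratory aptitude of C3 in step 3.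

**Step 3**
Reactants: 3 3-O-acetyl-tetra-O-benzyltaxifolin
Product: 4 (3R,4R)-3-acetoxy-7,9-bis(benzyloxy)-4-[3,4-bis(benzyloxy)phenyl]-3,4-dihydro-2H-1,5-benzodioxepin-2-one
Conditions: mCPBA (2 equiv), solid NaHCO3 buffer, CH2Cl2, 0 °C → rt, dark
Reagents that add atoms: mCPBA, OOC(=O)c1cccc(Cl)c1
Why: Baeyer–Villiger oxidation: the peracid adds to the C4 ketone, made more electrophilic by the α-acetoxy group, and in the Criegee adduct C4a migrates from C4 to the proximal peroxide oxygen as 3-chlorobenzoate leaves, which cleaves C4–C4a and forms the carboxyl C–O bond. The closest known reactions are the Baeyer–Villiger oxidations of polyalkoxyaryl ketones and of flavanones, which give aryl esters and 1,5-benzodioxepin-2-ones by aryl migration. The seven-membered ring arises by ring expansion (1,2-shift with oxygen insertion into the six-membered pyranone), not by a cyclisation. No stereocentre is formed, and C2 and C3 keep their configuration because none of their bonds is broken and the migrating carbon is sp2. The step needs C4a to migrate rather than C3: C4a has donor oxygens at both ortho positions and at the para position (O1, 5-OBn, 7-OBn), whereas the lone pair of O3 is tied up in the acetate, which is why an ester and not a silyl or alkyl ether sits on O3, since α-silyloxy and α-alkoxy carbons migrate well. Benzyl rather than allyl ethers leave no C=C bond for the peracid during the long reaction time expected for this conjugated ketone, and the buffer protects the benzylic C2–O1 bond.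

**Step 4**
Reactants: 4 benzodioxepinone
Product: 5 (3R,4R)-3-acetoxy-4-(3,4-dihydroxyphenyl)-7,9-dihydroxy-3,4-dihydro-2H-1,5-benzodioxepin-2-one
Conditions: H2 (1 atm), 10% Pd/C, EtOAc–THF, rt
Reagents that add atoms: none
Why: Catalytic hydrogenolysis of four primary benzyl aryl ethers, which should be cleaved much faster than the hindered secondary ring C4–O5 bond (as in the debenzylation of benzylated flavan-3-ols), in an aprotic solvent that leaves the aryl lactone and acetate intact; the swap is made here because the end game needs Pd(0)-labile groups next to a cinnamate C=C.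

**Step 5**
Reactants: 5 tetrahydroxy lactone; 6 allyl bromide
Product: 10 allyl (2R,3R)-3-[3,4-bis(allyloxy)phenyl]-2-hydroxy-3-[2,3,5-tris(allyloxy)phenoxy]propanoate, via tetraallyl lactone 7 (not isolated), via ring-opened phenol 8 (not isolated), via hexaallyl acetate 9 (not isolated)
Conditions: K2CO3, allyl bromide (excess), DMF, 0 °C → rt, Ar; then allyl alcohol, rt
Reagents that add atoms: allyl bromide (6), C=CCBr; allyl alcohol, OCC=C
Why: Williamson allylation of the four phenols followed by carbonate-catalysed transesterification, in which allyl alcohol opens the activated aryl lactone and removes the α-acetate, the freed C4a phenoxide is trapped at once by excess allyl bromide, all orders of events converge on 10, the aliphatic Cα–OH is not alkylated by K2CO3, and no bond to Cα or Cβ is broken.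

**Step 6**
Reactants: 10 α-hydroxy allyl ester
Product: 11 (2R,3R)-3-[3,4-bis(allyloxy)phenyl]-2-hydroxy-3-[2,3,5-tris(allyloxy)phenoxy]propanoic acid
Conditions: LiOH, THF–H2O, 0 °C; then cold 1 M HCl to pH 3
Reagents that add atoms: lithium hydroxide, [Li+].[OH-]
Why: Saponification (BAc2) of the single, α-hydroxy-activated ester at 0 °C, carried out because the carboxylate makes Cα–H non-acidic in step 8.

**Step 7**
Reactants: 12 4-fluoro-3-hydroxybenzaldehyde; 6 allyl bromide
Product: 13 3-(allyloxy)-4-fluorobenzaldehyde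
Conditions: allyl bromide, K2CO3, DMF, rt
Reagents that add atoms: allyl bromide (6), C=CCBr
Why: Williamson ether synthesis on the only acidic OH, under conditions where carbonate does not displace the aryl fluoride.

**Step 8**
Reactants: 11 α-hydroxy acid; 13 3-(allyloxy)-4-fluorobenzaldehyde; 6 allyl bromide
Product: 15 allyl (2R,3R)-2-[2-(allyloxy)-4-formylphenoxy]-3-[3,4-bis(allyloxy)phenyl]-3-[2,3,5-tris(allyloxy)phenoxy]propanoate, via aryl ether sodium carboxylate 14 (not isolated)
Conditions: NaH (2.3 equiv), DMF, 0 °C; 13, 0 → 40 °C; then allyl bromide, rt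
Reagents that add atoms: allyl bromide (6), C=CCBr
Why: SNAr (addition–elimination through the Meisenheimer adduct para to the formyl group) by the alkoxide of the carboxylate–alkoxide dianion, as in the arylation of lactic and mandelic acid dianions with activated fluoroarenes; the Cα–O bond is not touched so Cα stays R, the carboxylate suppresses enolisation and β-elimination of the ring A aryloxide, electron-rich ring A blocks Cβ–O and cannot undergo Smiles migration, and the carboxylate is then O-alkylated in the same flask.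

**Step 9**
Reactants: 15 aryl ether aldehyde
Product: 16 allyl (2R,3R)-2-[2-(allyloxy)-4-formylphenoxy]-3-{[5-(allyloxy)-3,6-dioxocyclohexa-1,4-dien-1-yl]oxy}-3-[3,4-bis(allyloxy)phenyl]propanoate
Conditions: (NH4)2Ce(NO3)6 (2.2 equiv), MeCN–H2O 4:1, 0 °C; used crude
Reagents that add atoms: water, O
Why: Ce(IV) oxidative dealkylation of a 1,4-dialkoxyarene to the p-quinone, in which the tetra-oxygenated ring A is the most easily oxidised arene, water attacks its radical cation at the only para-related oxygenated pair (C4a and C7) and expels two allyl alcohols, and Cβ–O is left on C8a as a quinone vinylogous ester.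

**Step 10**
Reactants: 16 quinone ether
Product: 17 allyl (2R,3R)-2-[2-(allyloxy)-4-formylphenoxy]-3-[3,4-bis(allyloxy)phenyl]-3-hydroxypropanoate
Conditions: K2CO3 (0.1–0.2 equiv), allyl alcohol (solvent, degassed), 0 °C; AcOH quench
Reagents that add atoms: none
Why: Base-catalysed alkoxy exchange at an alkoxy-1,4-benzoquinone (addition–elimination at the vinylogous ester carbon, the reaction by which methoxyquinones take up ethoxy groups in alkaline ethanol), in which allyl alkoxide cleaves the quinone C8a–O bond so that Cβ keeps its oxygen and its R configuration, exchange at the second alkoxy group and at the allyl ester is degenerate in this solvent, and the solvent excess drives the equilibrium.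

**Step 11**
Reactants: 18 (R)-danshensu; 6 allyl bromide
Product: 19 allyl (R)-3-[3,4-bis(allyloxy)phenyl]-2-hydroxypropanoate
Conditions: allyl bromide (3.5 equiv), K2CO3, DMF, rt, Ar
Reagents that add atoms: allyl bromide (6), C=CCBr
Why: Carbonate-mediated O-alkylation of the two phenols and the carboxylate, which leaves the less acidic secondary OH and the stereocentre untouched.

**Step 12**
Reactants: 19 triallyl danshensu
Product: 20 allyl (R)-3-[3,4-bis(allyloxy)phenyl]-2-(2-bromoacetoxy)propanoate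
Conditions: BrCH2COBr, pyridine, CH2Cl2, −10 → 0 °C
Reagents that add atoms: bromoacetyl bromide, BrCC(Br)=O
Why: O-acylation of the secondary alcohol by an acid bromide, which leaves the C–O bond of the stereocentre intact.

**Step 13**
Reactants: 20 bromoacetate
Product: 22 allyl (R)-3-[3,4-bis(allyloxy)phenyl]-2-[2-(triphenyl-λ5-phosphanylidene)acetoxy]propanoate, via phosphonium bromide 21 (not isolated)
Conditions: PPh3, toluene, rt; then CH2Cl2 / aq. Na2CO3, 0 °C
Reagents that add atoms: triphenylphosphine, c1ccc(cc1)P(c1ccccc1)c1ccccc1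
Why: SN2 quaternisation of PPh3 by the α-bromo ester, then deprotonation of the acidic phosphonium salt by aqueous carbonate to the stabilised ylide, mild enough to spare both esters.

**Step 14**
Reactants: 17 β-hydroxy aldehyde; 22 danshensu phosphorane
Product: 23 hepta-allyl derivative of the target: (E)-cinnamate, five aryl allyl ethers, two allyl esters, free Cβ–OH, (2R,3R) in the glycerate unit and (R) in the danshensu unit
Conditions: toluene, 60 °C
Reagents that add atoms: none
Why: Wittig olefination with an ester-stabilised ylide, which should give mainly the E-alkene through the reversible, thermodynamically controlled oxaphosphetane pathway and is neutral enough to tolerate the free Cβ–OH and the α-aryloxy ester.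

**Step 15**
Reactants: 23 hepta-allyl derivative
Product: 24 target CNP0159428.1
Conditions: Pd(PPh3)4 (cat.), morpholine (excess), THF, rt, Ar, dark; then cold dilute HCl, reversed-phase chromatography
Reagents that add atoms: none
Why: Tsuji–Trost deallylation in which Pd(0) ionises the five aryl allyl ethers and two allyl esters to π-allyl complexes that morpholine captures, under near-neutral conditions that spare the cinnamate C=C, both ester links and the acid-sensitive benzylic Cβ–OH.

**Compound list**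
1 | (2R,3R)-taxifolin | O[C@H]1C(=O)c2c(O)cc(O)cc2O[C@@H]1c1ccc(O)c(O)c1 | starting material
2 | (2R,3R)-5,7,3',4'-tetra-O-benzyltaxifolin | O[C@H]1C(=O)c2c(OCc3ccccc3)cc(OCc3ccccc3)cc2O[C@@H]1c1ccc(OCc2ccccc2)c(OCc2ccccc2)c1 | intermediate
3 | (2R,3R)-3-O-acetyl-5,7,3',4'-tetra-O-benzyltaxifolin | CC(=O)O[C@H]1C(=O)c2c(OCc3ccccc3)cc(OCc3ccccc3)cc2O[C@@H]1c1ccc(OCc2ccccc2)c(OCc2ccccc2)c1 | intermediate
4 | (3R,4R)-3-acetoxy-7,9-bis(benzyloxy)-4-[3,4-bis(benzyloxy)phenyl]-3,4-dihydro-2H-1,5-benzodioxepin-2-one | CC(=O)O[C@H]1C(=O)Oc2c(OCc3ccccc3)cc(OCc3ccccc3)cc2O[C@@H]1c1ccc(OCc2ccccc2)c(OCc2ccccc2)c1 | intermediate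
5 | (3R,4R)-3-acetoxy-4-(3,4-dihydroxyphenyl)-7,9-dihydroxy-3,4-dihydro-2H-1,5-benzodioxepin-2-one | CC(=O)O[C@H]1C(=O)Oc2c(O)cc(O)cc2O[C@@H]1c1ccc(O)c(O)c1 | intermediate
6 | allyl bromide | C=CCBr | starting material
7 | (3R,4R)-3-acetoxy-7,9-bis(allyloxy)-4-[3,4-bis(allyloxy)phenyl]-3,4-dihydro-2H-1,5-benzodioxepin-2-one | CC(=O)O[C@H]1C(=O)Oc2c(OCC=C)cc(OCC=C)cc2O[C@@H]1c1ccc(OCC=C)c(OCC=C)c1 | intermediate
8 | allyl (2R,3R)-2-acetoxy-3-[3,5-bis(allyloxy)-2-hydroxyphenoxy]-3-[3,4-bis(allyloxy)phenyl]propanoate | CC(=O)O[C@@H](C(=O)OCC=C)[C@H](Oc1cc(OCC=C)cc(OCC=C)c1O)c1ccc(OCC=C)c(OCC=C)c1 | intermediate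
9 | allyl (2R,3R)-2-acetoxy-3-[3,4-bis(allyloxy)phenyl]-3-[2,3,5-tris(allyloxy)phenoxy]propanoate | CC(=O)O[C@@H](C(=O)OCC=C)[C@H](Oc1cc(OCC=C)cc(OCC=C)c1OCC=C)c1ccc(OCC=C)c(OCC=C)c1 | intermediate
10 | allyl (2R,3R)-3-[3,4-bis(allyloxy)phenyl]-2-hydroxy-3-[2,3,5-tris(allyloxy)phenoxy]propanoate | O[C@@H](C(=O)OCC=C)[C@H](Oc1cc(OCC=C)cc(OCC=C)c1OCC=C)c1ccc(OCC=C)c(OCC=C)c1 | intermediate
11 | (2R,3R)-3-[3,4-bis(allyloxy)phenyl]-2-hydroxy-3-[2,3,5-tris(allyloxy)phenoxy]propanoic acid | O[C@@H](C(=O)O)[C@H](Oc1cc(OCC=C)cc(OCC=C)c1OCC=C)c1ccc(OCC=C)c(OCC=C)c1 | intermediate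
12 | 4-fluoro-3-hydroxybenzaldehyde | O=Cc1ccc(F)c(O)c1 | starting material
13 | 3-(allyloxy)-4-fluorobenzaldehyde | O=Cc1ccc(F)c(OCC=C)c1 | intermediate
14 | sodium (2R,3R)-2-[2-(allyloxy)-4-formylphenoxy]-3-[3,4-bis(allyloxy)phenyl]-3-[2,3,5-tris(allyloxy)phenoxy]propanoate | [Na+].O=Cc1ccc(O[C@@H](C(=O)[O-])[C@H](Oc2cc(OCC=C)cc(OCC=C)c2OCC=C)c2ccc(OCC=C)c(OCC=C)c2)c(OCC=C)c1 | intermediate
15 | allyl (2R,3R)-2-[2-(allyloxy)-4-formylphenoxy]-3-[3,4-bis(allyloxy)phenyl]-3-[2,3,5-tris(allyloxy)phenoxy]propanoate | O=Cc1ccc(O[C@@H](C(=O)OCC=C)[C@H](Oc2cc(OCC=C)cc(OCC=C)c2OCC=C)c2ccc(OCC=C)c(OCC=C)c2)c(OCC=C)c1 | intermediate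
16 | allyl (2R,3R)-2-[2-(allyloxy)-4-formylphenoxy]-3-{[5-(allyloxy)-3,6-dioxocyclohexa-1,4-dien-1-yl]oxy}-3-[3,4-bis(allyloxy)phenyl]propanoate | O=Cc1ccc(O[C@@H](C(=O)OCC=C)[C@H](OC2=CC(=O)C=C(OCC=C)C2=O)c2ccc(OCC=C)c(OCC=C)c2)c(OCC=C)c1 | intermediate
17 | allyl (2R,3R)-2-[2-(allyloxy)-4-formylphenoxy]-3-[3,4-bis(allyloxy)phenyl]-3-hydroxypropanoate | O=Cc1ccc(O[C@@H](C(=O)OCC=C)[C@H](O)c2ccc(OCC=C)c(OCC=C)c2)c(OCC=C)c1 | intermediate
18 | (R)-danshensu | O[C@H](Cc1ccc(O)c(O)c1)C(=O)O | starting material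
19 | allyl (R)-3-[3,4-bis(allyloxy)phenyl]-2-hydroxypropanoate | O[C@H](Cc1ccc(OCC=C)c(OCC=C)c1)C(=O)OCC=C | intermediate
20 | allyl (R)-3-[3,4-bis(allyloxy)phenyl]-2-(2-bromoacetoxy)propanoate | BrCC(=O)O[C@H](Cc1ccc(OCC=C)c(OCC=C)c1)C(=O)OCC=C | intermediate
21 | phosphonium bromide of 20 | [Br-].O=C(C[P+](c1ccccc1)(c1ccccc1)c1ccccc1)O[C@H](Cc1ccc(OCC=C)c(OCC=C)c1)C(=O)OCC=C | intermediate
22 | allyl (R)-3-[3,4-bis(allyloxy)phenyl]-2-[2-(triphenyl-λ5-phosphanylidene)acetoxy]propanoate | O=C(C=P(c1ccccc1)(c1ccccc1)c1ccccc1)O[C@H](Cc1ccc(OCC=C)c(OCC=C)c1)C(=O)OCC=C | intermediate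
23 | hepta-allyl derivative of the target | O=C(/C=C/c1ccc(O[C@@H](C(=O)OCC=C)[C@H](O)c2ccc(OCC=C)c(OCC=C)c2)c(OCC=C)c1)O[C@H](Cc1ccc(OCC=C)c(OCC=C)c1)C(=O)OCC=C | intermediate
24 | CNP0159428.1 | O=C(/C=C/c1ccc(O[C@@H](C(=O)O)[C@H](O)c2ccc(O)c(O)c2)c(O)c1)O[C@H](Cc1ccc(O)c(O)c1)C(=O)O | target

**Total step count:** 15.
**Longest linear sequence:** 11 (steps 1, 2, 3, 4, 5, 6, 8, 9, 10, 14, 15).

**Steps most likely to fail**

Step 3.
- Risk: the peracid may add too slowly to the strongly donor-conjugated C4 carbonyl. C3 may migrate in competition with C4a. Excess peracid may hydroxylate ring A.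
- Fallback: the same oxygen insertion is run one oxidation level lower as a Hock-type hydroperoxide rearrangement, which needs no addition to a deactivated carbonyl. It sets out from 3 and comes back at 4.
- Luche reduction (NaBH4, CeCl3, MeOH–THF, −40 °C) should give the 2,3-trans-3,4-trans flavan-4-ol F1.
- Urea–H2O2 with catalytic TsOH in THF at 0 °C exchanges the readily ionised C4–OH for OOH to give the 4-hydroperoxide F2.
- Under the same acid, ring A shifts from C4 to oxygen with loss of water. Excess H2O2 catches the ring-expanded oxocarbenium ion as the 2-hydroperoxy-1,5-benzodioxepine F3.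
- Dehydration of this alkoxy hydroperoxide with Ac2O/Et3N, as practised on ozonolysis-derived alkoxy hydroperoxides, gives lactone 4.

Step 10.
- Risk: under base the quinonyloxy group may be lost by β-elimination across Cα–Cβ. The freed Cβ alkoxide may start retro-aldol cleavage or take over the formyl-activated aryl ring from Cα–O (O→O Smiles migration). Cα may epimerise.
- Fallback: ring A is shed later and under acid, on a substrate that no longer carries the formyl group. It sets out from 15 and comes back at 23.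
- Wittig olefination of 15 with 22 (toluene, 60 °C) should give the ring A-bearing cinnamate F4.
- Ce(IV) ammonium nitrate (MeCN–H2O, 0 °C) converts F4 into the quinone ether F5.
- Catalytic camphorsulfonic acid in allyl alcohol at rt then exchanges the alkoxy group by the acid-catalysed path known from the etherification of hydroxyquinones with alcohols. No alkoxide is present at any time, and the product is 23.

Step 8.
- Risk: the hindered, sodium-chelated alkoxide may attack the donor-substituted fluoroarene too slowly. Reversible addition to the aldehyde, hydride transfer to it, or base-induced breakdown of DMF could then take over.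
- Fallback: polarity is reversed so that Cα becomes the electrophile, and two Mitsunobu inversions give net retention. It sets out from 10 (and 6) and comes back at 15.
- Mitsunobu reaction of 10 with 4-nitrobenzoic acid (PPh3, DIAD, THF, 0 °C) should give the (2S,3R)-4-nitrobenzoate F6.
- K2CO3 in allyl alcohol at 0 °C, degenerate for the allyl ester, frees the (2S,3R)-alcohol F7.
- The phenol partner 3-(allyloxy)-4-hydroxybenzaldehyde F8 comes from the dianion of 3,4-dihydroxybenzaldehyde (NaH, DMSO) and one equivalent of 6, which alkylates the more nucleophilic 3-oxide.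
- A second Mitsunobu reaction of F7 with F8 inverts Cα back to R and gives 15.

**Further compounds**
F1 | step 3 | (2R,3S,4R)-3-acetoxy-5,7-bis(benzyloxy)-2-[3,4-bis(benzyloxy)phenyl]chroman-4-ol | CC(=O)O[C@H]1[C@H](O)c2c(OCc3ccccc3)cc(OCc3ccccc3)cc2O[C@@H]1c1ccc(OCc2ccccc2)c(OCc2ccccc2)c1
F2 | step 3 | 4-hydroperoxide derived from F1 (C4 epimers) | CC(=O)O[C@H]1C(OO)c2c(OCc3ccccc3)cc(OCc3ccccc3)cc2O[C@@H]1c1ccc(OCc2ccccc2)c(OCc2ccccc2)c1
F3 | step 3 | 3-acetoxy-7,9-bis(benzyloxy)-4-[3,4-bis(benzyloxy)phenyl]-2-hydroperoxy-3,4-dihydro-2H-1,5-benzodioxepine (C2 epimers) | CC(=O)O[C@H]1C(OO)Oc2c(OCc3ccccc3)cc(OCc3ccccc3)cc2O[C@@H]1c1ccc(OCc2ccccc2)c(OCc2ccccc2)c1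
F4 | step 10 | hepta-allyl derivative of the target carrying the 2,3,5-tris(allyloxy)phenyl ether on Cβ–O | O=C(/C=C/c1ccc(O[C@@H](C(=O)OCC=C)[C@H](Oc2cc(OCC=C)cc(OCC=C)c2OCC=C)c2ccc(OCC=C)c(OCC=C)c2)c(OCC=C)c1)O[C@H](Cc1ccc(OCC=C)c(OCC=C)c1)C(=O)OCC=C
F5 | step 10 | hepta-allyl derivative of the target carrying the 5-(allyloxy)-3,6-dioxocyclohexa-1,4-dien-1-yl ether on Cβ–O | O=C(/C=C/c1ccc(O[C@@H](C(=O)OCC=C)[C@H](OC2=CC(=O)C=C(OCC=C)C2=O)c2ccc(OCC=C)c(OCC=C)c2)c(OCC=C)c1)O[C@H](Cc1ccc(OCC=C)c(OCC=C)c1)C(=O)OCC=C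
F6 | step 8 | allyl (2S,3R)-3-[3,4-bis(allyloxy)phenyl]-2-(4-nitrobenzoyloxy)-3-[2,3,5-tris(allyloxy)phenoxy]propanoate | O=C(O[C@H](C(=O)OCC=C)[C@H](Oc1cc(OCC=C)cc(OCC=C)c1OCC=C)c1ccc(OCC=C)c(OCC=C)c1)c1ccc([N+](=O)[O-])cc1
F7 | step 8 | allyl (2S,3R)-3-[3,4-bis(allyloxy)phenyl]-2-hydroxy-3-[2,3,5-tris(allyloxy)phenoxy]propanoate | O[C@H](C(=O)OCC=C)[C@H](Oc1cc(OCC=C)cc(OCC=C)c1OCC=C)c1ccc(OCC=C)c(OCC=C)c1
F8 | step 8 | 3-(allyloxy)-4-hydroxybenzaldehyde | O=Cc1ccc(O)c(OCC=C)c1
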